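**Retrosynthetic overview**
- The only stereocentre, C2 (S), is bought in (2S)-hesperetin 1. Its 3'-OH marks the coupling carbon and its 4'-OMe is already in place; 7-O-methylation gives 2 and triflation gives 3.
- The flavone half comes from apigenin 4: tribenzyl ether 5, then C8 bromination to 6.
- Key disconnection: the C3'–C8'' biaryl bond, made by an electroreductive nickel/palladium cross-electrophile coupling of 3 with 6 to give 7.
- Hydrogenolysis of the three benzyl ethers of 7 gives target 8.
- No ring is built: the chromanone and flavone ring systems are both purchased, and only the inter-unit biaryl bond is formed.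

Assumption: (2S)-hesperetin is bought as the single (S)-enantiomer (aglycone of the citrus glycoside hesperidin) and its ee is confirmed by chiral HPLC before use; the target is read as (2S)-2,3-dihydroginkgetin with no defined biaryl axis.

**Step 1**
Reactants: 1 (2S)-hesperetin [(2S)-5,7-dihydroxy-2-(3-hydroxy-4-methoxyphenyl)chroman-4-one]
Product: 2 (2S)-7-O-methylhesperetin [(2S)-5-hydroxy-2-(3-hydroxy-4-methoxyphenyl)-7-methoxychroman-4-one]
Conditions: MeOH (1.1 equiv), PPh3 (1.1 equiv), DIAD (1.05 equiv), THF, 0 °C to rt, 3 h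
Reagents that add atoms: methanol, CO
Why: Mitsunobu O-methylation picks the most acidic phenol (7-OH, para to the carbonyl) over the 3'-OH and the hydrogen-bonded 5-OH, and its neutral conditions avoid the base-induced chalcone ring-opening that would racemise C2.

**Step 2**
Reactants: 2 (2S)-7-O-methylhesperetin
Product: 3 5-[(2S)-5-hydroxy-7-methoxy-4-oxochroman-2-yl]-2-methoxyphenyl trifluoromethanesulfonate
Conditions: Tf2O (1.1 equiv), pyridine (3 equiv), CH2Cl2, −40 to 0 °C
Reagents that add atoms: trifluoromethanesulfonic anhydride, O=S(=O)(OS(=O)(=O)C(F)(F)F)C(F)(F)F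
Why: O-sulfonylation of the only free, non-chelated phenol (3'-OH); the 5-OH is tied up in its hydrogen bond to C4=O, and pyridine at low temperature is too weak a base to enolise the flavanone, so C2 stays S.

**Step 3**
Reactants: 4 apigenin [5,7-dihydroxy-2-(4-hydroxyphenyl)-4H-chromen-4-one]
Product: 5 5,7-bis(benzyloxy)-2-[4-(benzyloxy)phenyl]-4H-chromen-4-one
Conditions: BnBr (4 equiv), K2CO3 (5 equiv), Bu4NI (5 mol%), DMF, 80 °C, 12 h
Reagents that add atoms: benzyl bromide, BrCc1ccccc1
Why: Williamson etherification; excess reagent and heat also alkylate the chelated 5-OH, and benzyl is chosen because it is removed later without touching the two methyl ethers of the target.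

**Step 4**
Reactants: 5 5,7-bis(benzyloxy)-2-[4-(benzyloxy)phenyl]-4H-chromen-4-one
Product: 6 8-bromo-5,7-bis(benzyloxy)-2-[4-(benzyloxy)phenyl]-4H-chromen-4-one
Conditions: NBS (1.05 equiv), DMF, 0 °C to rt, dark
Reagents that add atoms: N-bromosuccinimide, O=C1CCC(=O)N1Br
Why: Electrophilic aromatic bromination; in 5-O-alkylated 5,7-dialkoxyflavones C8 is the most nucleophilic position of ring A, and ionic conditions in the dark avoid benzylic bromination.

**Step 5**
Reactants: 3 5-[(2S)-5-hydroxy-7-methoxy-4-oxochroman-2-yl]-2-methoxyphenyl trifluoromethanesulfonate; 6 8-bromo-5,7-bis(benzyloxy)-2-[4-(benzyloxy)phenyl]-4H-chromen-4-one (1.3 equiv)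
Product: 7 5,7-bis(benzyloxy)-2-[4-(benzyloxy)phenyl]-8-{5-[(2S)-5-hydroxy-7-methoxy-4-oxochroman-2-yl]-2-methoxyphenyl}-4H-chromen-4-one
Conditions: NiBr2·dme (10 mol%), 4,4'-di-tert-butyl-2,2'-bipyridine (10 mol%), PdCl2(dppp) (10 mol%), LiBr (0.2 M), DMF, undivided cell, Zn anode, Ni-foam cathode, constant current 2 mA cm−2, 2.5 F mol−1, 40 °C, Ar
Reagents that add atoms: none
Why: Proposed new method: an electroreductive nickel/palladium dual-catalysed cross-Ullmann coupling, not yet shown under electrolysis or on flavonoid partners, in which zerovalent palladium–dppp inserts selectively into the C–OTf bond of 3 while cathodically generated zerovalent nickel–bipyridine inserts selectively into the C–Br bond of 6, the di-ortho-substituted arylnickel bromide cannot homocouple and passes its aryl group to the arylpalladium species, and reductive elimination at palladium forms the C3'–C8'' bond; current-controlled dosing of electrons keeps the two aryl-metal pools matched, the cathode sits at the nickel wave, positive of flavone and aryl ketone reduction, and the neutral base-free medium leaves C2 (S) untouched (no new stereocentre, the biaryl axis is not defined in the target); closest known reaction type is the zinc-powder-driven nickel/palladium cross-Ullmann coupling of aryl bromides with aryl triflates, together with nickel-catalysed electroreductive aryl halide coupling at a sacrificial zinc anode.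

**Step 6**
Reactants: 7 5,7-bis(benzyloxy)-2-[4-(benzyloxy)phenyl]-8-{5-[(2S)-5-hydroxy-7-methoxy-4-oxochroman-2-yl]-2-methoxyphenyl}-4H-chromen-4-one
Product: 8 5,7-dihydroxy-8-{5-[(2S)-5-hydroxy-7-methoxy-4-oxochroman-2-yl]-2-methoxyphenyl}-2-(4-hydroxyphenyl)-4H-chromen-4-one [(2S)-2,3-dihydroginkgetin, CNP0169789.1]
Conditions: H2 (1 atm), 10% Pd/C, THF/MeOH 1:1, rt, 2–4 h, monitored by HPLC
Reagents that add atoms: none
Why: Catalytic hydrogenolysis removes the three benzyl ethers under neutral conditions, leaving the methyl ethers, the flavone C2''=C3'' bond and the flavanone C2–O bond intact over a short reaction time, so C2 remains S (checked by chiral HPLC).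

**Compound list**
1 | (2S)-hesperetin | Oc1cc(O)c2c(c1)O[C@H](c1ccc(OC)c(O)c1)CC2=O | starting material
2 | (2S)-7-O-methylhesperetin | COc1cc(O)c2c(c1)O[C@H](c1ccc(OC)c(O)c1)CC2=O | intermediate
3 | 5-[(2S)-5-hydroxy-7-methoxy-4-oxochroman-2-yl]-2-methoxyphenyl trifluoromethanesulfonate | COc1cc(O)c2c(c1)O[C@H](c1ccc(OC)c(OS(=O)(=O)C(F)(F)F)c1)CC2=O | intermediate
4 | apigenin | O=c1cc(-c2ccc(O)cc2)oc2cc(O)cc(O)c12 | starting material
5 | 5,7-bis(benzyloxy)-2-[4-(benzyloxy)phenyl]-4H-chromen-4-one | O=c1cc(-c2ccc(OCc3ccccc3)cc2)oc2cc(OCc3ccccc3)cc(OCc3ccccc3)c12 | intermediate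
6 | 8-bromo-5,7-bis(benzyloxy)-2-[4-(benzyloxy)phenyl]-4H-chromen-4-one | O=c1cc(-c2ccc(OCc3ccccc3)cc2)oc2c(Br)c(OCc3ccccc3)cc(OCc3ccccc3)c12 | intermediate
7 | 5,7-bis(benzyloxy)-2-[4-(benzyloxy)phenyl]-8-{5-[(2S)-5-hydroxy-7-methoxy-4-oxochroman-2-yl]-2-methoxyphenyl}-4H-chromen-4-one | COc1cc(O)c2c(c1)O[C@H](c1ccc(OC)c(-c3c(OCc6ccccc6)cc(OCc6ccccc6)c4c(=O)cc(-c5ccc(OCc6ccccc6)cc5)oc34)c1)CC2=O | intermediate
8 | (2S)-2,3-dihydroginkgetin (CNP0169789.1) | COc1cc(O)c2c(c1)O[C@H](c1ccc(OC)c(-c3c(O)cc(O)c4c(=O)cc(-c5ccc(O)cc5)oc34)c1)CC2=O | target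

**Totals**
Total step count: 6. Longest linear sequence: 4 steps (1 → 2 → 3 → 7 → 8, or 4 → 5 → 6 → 7 → 8).

**Three steps most likely to fail**

Step 5 (the proposed new coupling). The risks are slow aryl transfer from the hindered arylnickel species, homocoupling of 3, hydrodebromination of 6 back to 5, and cathodic reduction of the carbonyl groups. The fallback uses known chemistry and sets out from 6. Bromide 6 is stannylated with hexamethylditin and Pd(PPh3)4 in toluene at 100 °C to give 8-(trimethylstannyl)-5,7-bis(benzyloxy)-2-[4-(benzyloxy)phenyl]-4H-chromen-4-one F1. F1 is then joined to triflate 3 by a copper-accelerated Stille coupling (Pd(PPh3)4, CuCl, LiCl, DMSO, 60 °C). This is neutral, so C2 is not at risk, and it comes back to the route at 7.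

Step 6 (global debenzylation). The risks are over-reduction of the flavone C2''=C3'' bond, hydrogenolysis of the benzylic C2–O bond of the flavanone, and poor solubility of the biflavonoid. The fallback sets out from 7 and replaces hydrogenolysis by Lewis-acid ether cleavage: BCl3 (8 equiv) with pentamethylbenzene (10 equiv) as benzyl-cation scavenger in CH2Cl2 at −78 °C, then MeOH quench. At this temperature the non-chelated methyl ethers survive. It comes back at 8 and makes no new intermediate (F0).

Step 4 (C8 bromination). The risks are dibromination, bromination at C6, C3 or ring B, and benzylic bromination. The fallback sets out from 5 and gives up the bromide and the cross-electrophile pairing. Compound 5 is iodinated with NIS and catalytic CF3CO2H in MeCN/CH2Cl2 at 0 °C to give 8-iodo-5,7-bis(benzyloxy)-2-[4-(benzyloxy)phenyl]-4H-chromen-4-one F2. F2 is stannylated (hexamethylditin, Pd(PPh3)4, toluene, 80 °C) to the stannane F1 described above, and F1 is Stille-coupled with 3 as in the step 5 fallback, coming back at 7.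

**Further compounds**
F1 | step 5 | 8-(trimethylstannyl)-5,7-bis(benzyloxy)-2-[4-(benzyloxy)phenyl]-4H-chromen-4-one | C[Sn](C)(C)c1c(OCc2ccccc2)cc(OCc2ccccc2)c2c(=O)cc(-c3ccc(OCc4ccccc4)cc3)oc12
F0 | step 6 | none | none
F2 | step 4 | 8-iodo-5,7-bis(benzyloxy)-2-[4-(benzyloxy)phenyl]-4H-chromen-4-one | Ic1c(OCc2ccccc2)cc(OCc2ccccc2)c2c(=O)cc(-c3ccc(OCc4ccccc4)cc3)oc12
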